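**Retrosynthetic overview** (isochromene numbering: C1, O2, C3, C4, C4a, C5–C8, C8a)
1. Last operation, both rings from two acyclic pieces: an anionic [4+2] annulation (conjugate addition at C4a, then Dieckmann closure C8a–C8) of a chiral acyloxy keto ester enolate onto a 5-silyloxy-2-ynal builds ring A; the acid work-up then closes ring B (O2–C1) by desilylation, lactol formation and dehydration.
2. Keto ester piece (C5–C8, already carrying the stearate): acylation of an (R)-α-hydroxy-β-keto ester made by catalytic asymmetric α-hydroxylation of methyl 2-methylacetoacetate (sets C7).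
3. Ynal piece (C1, C3, C4, C4a, C8a): (R)-propylene oxide (sets C3) opened by lithiated propiolaldehyde diethyl acetal, then one-pot O-silylation and acetal unmasking.
4. Ring order: carbocycle A first, pyran B second, in the same flask; no aromatic intermediate is involved.

Which ligand enantiomer gives the (R)-ketol in step 1 is to be established on the first run.

**Step 1**
Reactants: 1 methyl 2-methyl-3-oxobutanoate
Product: 2 methyl (2R)-2-hydroxy-2-methyl-3-oxobutanoate
Conditions: Ni(ClO4)2·6H2O (10 mol %), DBFOX/Ph = 4,6-bis(4-phenyl-4,5-dihydro-1,3-oxazol-2-yl)dibenzofuran (11 mol %, of the enantiomeric series that gives (R)-2), racemic 3-phenyl-2-(phenylsulfonyl)oxaziridine (1.2 equiv), 4 Å MS, CH2Cl2, rt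
Reagents that add atoms: 3-phenyl-2-(phenylsulfonyl)oxaziridine, O=S(=O)(N1OC1c1ccccc1)c1ccccc1
Why: The keto ester binds the chiral nickel bis(oxazoline) Lewis acid through both carbonyl oxygens, and the planar enolate takes an oxygen atom from the N-sulfonyloxaziridine on its unshielded face, which sets the quaternary centre C7 as R (catalytic asymmetric electrophilic α-hydroxylation of a 1,3-dicarbonyl compound, Davis-type oxygen transfer).

**Step 2**
Reactants: 2 methyl (2R)-2-hydroxy-2-methyl-3-oxobutanoate; 3 octadecanoyl chloride (stearoyl chloride)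
Product: 4 methyl (2R)-2-methyl-2-(octadecanoyloxy)-3-oxobutanoate
Conditions: pyridine (3 equiv), DMAP (0.2 equiv), CH2Cl2, 0 °C to rt
Reagents that add atoms: none
Why: DMAP-catalysed acylation through the acylpyridinium ion esterifies the tertiary ketol without touching any bond at C7, and the acylated ketol can no longer racemise by an α-ketol shift.

**Step 3**
Reactants: 5 3,3-diethoxyprop-1-yne; 6 (R)-2-methyloxirane
Product: 8 (2R)-6,6-diethoxyhex-4-yn-2-ol, via lithium acetylide 7 (not isolated)
Conditions: n-BuLi, THF, −78 °C; BF3·OEt2, then 6, −78 °C; then H2O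
Reagents that add atoms: none
Why: BF3-assisted epoxide opening by the lithium acetylide (Yamaguchi alkynylation) is an SN2 attack at the unsubstituted carbon, so the stereocentre of 6 is untouched and becomes C3 (R).

**Step 4**
Reactants: 8 (2R)-6,6-diethoxyhex-4-yn-2-ol
Product: 11 (5R)-5-(triethylsilyloxy)hex-2-ynal, via silyl ether acetal 9 (not isolated), via collidinium salt 10 (not isolated)
Conditions: Et3SiOTf (3.2 equiv), 2,4,6-collidine (4.5 equiv), CH2Cl2, 0 °C; then H2O, rt
Reagents that add atoms: triethylsilyl trifluoromethanesulfonate, CC[Si](CC)(CC)OS(=O)(=O)C(F)(F)F; water, O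
Why: The silyl triflate first silylates the alcohol and then ionises the acetal to an oxocarbenium ion that collidine traps as a pyridinium salt, which water hydrolyses to the aldehyde under near-neutral conditions (trialkylsilyl triflate/collidine acetal cleavage), so the sensitive ynal and the silyl ether survive and C3 is unaffected.

**Step 5 (key step)**
Reactants: 4 methyl (2R)-2-methyl-2-(octadecanoyloxy)-3-oxobutanoate; 11 (5R)-5-(triethylsilyloxy)hex-2-ynal
Product: 18 (3R,7R)-3,7-dimethyl-6,8-dioxo-3,4,7,8-tetrahydro-6H-isochromen-7-yl octadecanoate, via lithium enolate 12 (not isolated), via aluminium complex 13 (not isolated), via Michael adduct 14 (not isolated), via silyl ether triketone 15 (not isolated), via hydroxy aldehyde 16 (not isolated), via lactol 17 (not isolated)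
Conditions: 4, LiN(SiMe3)2 (1.05 equiv), THF, −78 °C; add to 11 precomplexed with Al(OC6H3-2,6-Ph2)3 (1.2 equiv, from AlMe3 + 3 equiv 2,6-diphenylphenol) in toluene, −78 °C, then to 0 °C; then 2 M HCl, THF, rt
Reagents that add atoms: none
Why: Proposed new method: the bulky aluminium tris(2,6-diphenylphenoxide) binds the aldehyde oxygen of 11 and buries the carbonyl carbon, so enolate 12 can only attack the exposed alkyne carbon C4a to give allenolate 14, whose central carbon C8a closes onto the methyl ester in a six-membered Dieckmann condensation (ring A), after which acid removes the silyl group so that the C3 hydroxyl adds to the formyl group and loses water to the cross-conjugated enol ether (ring B); the closest known reactions are Michael–Dieckmann anionic [4+2] annulations of the Staunton–Weinreb and Hauser type and conjugate additions of lithium enolates to unsaturated aldehydes shielded by this aluminium reagent, and no stereocentre is formed because C7 and C3 are carried in unchanged.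

**Compound list**
1 | methyl 2-methyl-3-oxobutanoate | CC(=O)C(C)C(=O)OC | starting material
2 | methyl (2R)-2-hydroxy-2-methyl-3-oxobutanoate | O[C@](C)(C(C)=O)C(=O)OC | intermediate
3 | octadecanoyl chloride | CCCCCCCCCCCCCCCCCC(=O)Cl | starting material
4 | methyl (2R)-2-methyl-2-(octadecanoyloxy)-3-oxobutanoate | CCCCCCCCCCCCCCCCCC(=O)O[C@](C)(C(C)=O)C(=O)OC | intermediate
5 | 3,3-diethoxyprop-1-yne | C#CC(OCC)OCC | starting material
6 | (R)-2-methyloxirane | C[C@@H]1CO1 | starting material
7 | (3,3-diethoxyprop-1-yn-1-yl)lithium | [Li]C#CC(OCC)OCC | intermediate (not isolated)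
8 | (2R)-6,6-diethoxyhex-4-yn-2-ol | C[C@@H](O)CC#CC(OCC)OCC | intermediate
9 | {[(2R)-6,6-diethoxyhex-4-yn-2-yl]oxy}triethylsilane | C[C@@H](O[Si](CC)(CC)CC)CC#CC(OCC)OCC | intermediate (not isolated)
10 | 1-[(5R)-1-ethoxy-5-(triethylsilyloxy)hex-2-yn-1-yl]-2,4,6-trimethylpyridinium triflate (C1 epimers) | C[C@@H](O[Si](CC)(CC)CC)CC#CC(OCC)[n+]1c(C)cc(C)cc1C.[O-]S(=O)(=O)C(F)(F)F | intermediate (not isolated)
11 | (5R)-5-(triethylsilyloxy)hex-2-ynal | C[C@@H](O[Si](CC)(CC)CC)CC#CC=O | intermediate
12 | lithium (3R)-4-methoxy-3-methyl-3-(octadecanoyloxy)-4-oxobut-1-en-2-olate | CCCCCCCCCCCCCCCCCC(=O)O[C@](C)(C(=C)O[Li])C(=O)OC | intermediate (not isolated)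
13 | aluminium tris(2,6-diphenylphenoxide) complex of 11 (bound at the aldehyde oxygen) | C[C@@H](O[Si](CC)(CC)CC)CC#CC=[O+][Al-](Oc1c(-c2ccccc2)cccc1-c1ccccc1)(Oc1c(-c2ccccc2)cccc1-c1ccccc1)Oc1c(-c2ccccc2)cccc1-c1ccccc1 | intermediate (not isolated)
14 | lithium tris(2,6-diphenylphenoxy){[(6R)-6-(methoxycarbonyl)-6-(octadecanoyloxy)-5-oxo-3-[(2R)-2-(triethylsilyloxy)propyl]hepta-1,2-dien-1-yl]oxy}aluminate | [Li+].CCCCCCCCCCCCCCCCCC(=O)O[C@](C)(C(=O)CC(C[C@@H](C)O[Si](CC)(CC)CC)=C=CO[Al-](Oc1c(-c2ccccc2)cccc1-c1ccccc1)(Oc1c(-c2ccccc2)cccc1-c1ccccc1)Oc1c(-c2ccccc2)cccc1-c1ccccc1)C(=O)OC | intermediate (not isolated)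
15 | (1R)-3-formyl-1-methyl-2,6-dioxo-4-[(2R)-2-(triethylsilyloxy)propyl]cyclohex-3-en-1-yl octadecanoate | CCCCCCCCCCCCCCCCCC(=O)O[C@]1(C)C(=O)CC(C[C@@H](C)O[Si](CC)(CC)CC)=C(C=O)C1=O | intermediate (not isolated)
16 | (1R)-3-formyl-4-[(2R)-2-hydroxypropyl]-1-methyl-2,6-dioxocyclohex-3-en-1-yl octadecanoate | CCCCCCCCCCCCCCCCCC(=O)O[C@]1(C)C(=O)CC(C[C@@H](C)O)=C(C=O)C1=O | intermediate (not isolated)
17 | (3R,7R)-1-hydroxy-3,7-dimethyl-6,8-dioxo-3,4,5,6,7,8-hexahydro-1H-isochromen-7-yl octadecanoate (C1 epimers) | CCCCCCCCCCCCCCCCCC(=O)O[C@]1(C)C(=O)CC2=C(C(O)O[C@H](C)C2)C1=O | intermediate (not isolated)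
18 | (3R,7R)-3,7-dimethyl-6,8-dioxo-3,4,7,8-tetrahydro-6H-isochromen-7-yl octadecanoate | CCCCCCCCCCCCCCCCCC(=O)O[C@]1(C)C(=O)C=C2C[C@@H](C)OC=C2C1=O | target

**Totals**
Total step count: 5. Longest linear sequence: 3 steps (1 → 2 → 4 → 18, or 5/6 → 8 → 11 → 18).

**Three steps most likely to fail**

Step 5. The risks are 1,2-addition to the aldehyde if shielding is incomplete, γ-deprotonation of the ynal by the enolate, intramolecular Claisen attack of the enolate on its own stearate (furanone formation), and a slow Dieckmann closure from the hindered aluminate. The fallback sets out from 4 and 11 and comes back to the route at 18. Compound 4 is enolised under soft conditions (Me3SiOTf, Et3N, CH2Cl2, 0 °C) to the trimethylsilyl enol ether F1, so that no free enolate is ever present. F1 is added to 11 under iminium catalysis (dibenzylammonium trifluoroacetate, 20 mol %, CH2Cl2 with 2 equiv H2O, −20 °C), where the aldehyde carbon is tied up as the iminium ion and the soft π-nucleophile attacks C4a, to give the keto enal F2 as an E/Z mixture. F2 is then closed with LiN(SiMe3)2 in THF (−78 to 0 °C) followed by 2 M HCl, which again forms ring A and ring B in one pot and gives 18.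

Step 1. Enantioselectivity may be only moderate for this small acyclic keto ester, and any (S)-ketol would end up as the C7 epimer of the target. The fallback sets out from 1 and comes back to the route at 18. Compound 1 is hydroxylated without a chiral catalyst (dimethyldioxirane in acetone, rt) to the racemic ketol F3, which is acylated with 3 as in step 2 to the racemic acyloxy keto ester F4. F4 is taken through the step 5 conditions with enantiopure 11; because C3 is fixed, this gives 18 together with its C7 epimer F5 as diastereomers, which are separated by preparative HPLC.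

Step 4. Ionisation of the alkynyl acetal may be sluggish, and the liberated ynal can add collidine or water. The fallback sets out from 6 and comes back to the route at 11, and 5 is then not needed. Epoxide 6 is opened with LiC≡CH·H2NCH2CH2NH2 in DMSO to (2R)-pent-4-yn-2-ol F6, which is silylated (Et3SiCl, imidazole, CH2Cl2) to its triethylsilyl ether F7. F7 is deprotonated with n-BuLi (THF, −78 °C), formylated with DMF and quenched into aqueous KH2PO4 to give 11.

**Further compounds**
F1 | step 5 | methyl (2R)-2-methyl-2-(octadecanoyloxy)-3-(trimethylsilyloxy)but-3-enoate | CCCCCCCCCCCCCCCCCC(=O)O[C@](C)(C(=C)O[Si](C)(C)C)C(=O)OC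
F2 | step 5 | methyl (2R)-2-methyl-2-(octadecanoyloxy)-3,7-dioxo-5-[(2R)-2-(triethylsilyloxy)propyl]hept-5-enoate (E/Z mixture) | CCCCCCCCCCCCCCCCCC(=O)O[C@](C)(C(=O)CC(C[C@@H](C)O[Si](CC)(CC)CC)=CC=O)C(=O)OC
F3 | step 1 | methyl 2-hydroxy-2-methyl-3-oxobutanoate (racemate) | CC(=O)C(C)(O)C(=O)OC
F4 | step 1 | methyl 2-methyl-2-(octadecanoyloxy)-3-oxobutanoate (racemate) | CCCCCCCCCCCCCCCCCC(=O)OC(C)(C(C)=O)C(=O)OC
F5 | step 1 | (3R,7S)-3,7-dimethyl-6,8-dioxo-3,4,7,8-tetrahydro-6H-isochromen-7-yl octadecanoate | CCCCCCCCCCCCCCCCCC(=O)O[C@@]1(C)C(=O)C=C2C[C@@H](C)OC=C2C1=O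
F6 | step 4 | (2R)-pent-4-yn-2-ol | C[C@@H](O)CC#C
F7 | step 4 | triethyl{[(2R)-pent-4-yn-2-yl]oxy}silane | C[C@@H](O[Si](CC)(CC)CC)CC#C
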